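The cycloundecene (ring atoms C1–C11, C1 carrying CO2H) is disconnected at C2–C3, the bond between the acrylate β-carbon and the CH2 lying homoallylic to the exocyclic methylene on C5. The unit C5(=CH2)–C4H2–C3H2 is the ring-opened form of a (1-substituted cyclopropyl)methyl radical. One tin-mediated radical cascade therefore opens a cyclopropane, unveils the C5 methylidene, closes the eleven-membered ring by addition of the C3 radical to a β-sulfonyl acrylate and restores the (E)-C1=C2 alkene by loss of sulfonyl radical. The precursor is an acyclic iodomethylcyclopropane bearing both carbinol centres, the angelate and a tert-butyl ester.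

Key step: step 13

Remark: vinyl sulfide 18 and sulfones 19–21 are drawn as the (E)-isomers expected to predominate; this geometry is erased in step 13, so any (Z)-material can be carried along.

Step 1
Reactants: 1 tert-butyl cyclopropanecarboxylate; 2 3,3-dimethylglutaric anhydride
Product: 4 5-[1-(tert-butoxycarbonyl)cyclopropyl]-3,3-dimethyl-5-oxopentanoic acid, via lithium enolate 3 (not isolated)
Conditions: LiN(iPr)2 (2.2 equiv), 1 (2.2 equiv), THF, −78 °C; then 2, −78 → −20 °C; aq. HCl
Reagents that add atoms: none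
Why: Claisen-type C-acylation in which the lithium ester enolate 3 opens the cyclic anhydride once, the carboxylate so released shielding the product from a second addition and the excess enolate absorbing the acidity of the new ketone α-CH2.

Step 2
Reactants: 4 5-[1-(tert-butoxycarbonyl)cyclopropyl]-3,3-dimethyl-5-oxopentanoic acid
Product: 6 tert-butyl 1-[(2S)-4,4-dimethyl-6-oxooxan-2-yl]cyclopropane-1-carboxylate, via hydroxy acid 5 (not isolated)
Conditions: H2 (50 bar), [RuCl(p-cymene)((S)-BINAP)]Cl (1 mol %), MeOH, 60 °C; then TsOH (cat.), toluene, rt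
Reagents that add atoms: none
Why: Noyori asymmetric hydrogenation of a β-keto ester, in which chelation of both carbonyls to the (S)-BINAP–ruthenium hydride should direct hydride to the face giving the (S)-carbinol (C6 of the target), as for other α,α-disubstituted β-keto esters, after which the δ-hydroxy acid 5 lactonises under acid catalysis.

Step 3
Reactants: 6 tert-butyl 1-[(2S)-4,4-dimethyl-6-oxooxan-2-yl]cyclopropane-1-carboxylate
Product: 7 (1S)-1-[1-(hydroxymethyl)cyclopropyl]-3,3-dimethylpentane-1,5-diol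
Conditions: LiAlH4, THF, 0 °C → reflux; aq. NaOH work-up
Reagents that add atoms: none
Why: Exhaustive hydride reduction opens the lactone and reduces the hindered tert-butyl ester to the neopentyl-type alcohol without affecting the cyclopropane or the carbinol centre.

Step 4
Reactants: 7 (1S)-1-[1-(hydroxymethyl)cyclopropyl]-3,3-dimethylpentane-1,5-diol
Product: 8 4-[(4S)-6,6-dimethyl-5,7-dioxaspiro[2.5]octan-4-yl]-3,3-dimethylbutan-1-ol
Conditions: 2,2-dimethoxypropane, PPTS (cat.), CH2Cl2, rt; aq. work-up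
Reagents that add atoms: 2,2-dimethoxypropane COC(C)(C)OC
Why: Acetalisation under thermodynamic control should pick the 1,3-diol as a six-membered 1,3-dioxane and leave the remote primary alcohol free after work-up.

Step 5
Reactants: 8 4-[(4S)-6,6-dimethyl-5,7-dioxaspiro[2.5]octan-4-yl]-3,3-dimethylbutan-1-ol
Product: 9 4-[(4S)-6,6-dimethyl-5,7-dioxaspiro[2.5]octan-4-yl]-3,3-dimethylbutanal
Conditions: TEMPO (10 mol %), PhI(OAc)2, CH2Cl2, rt
Reagents that add atoms: none
Why: TEMPO-catalysed oxidation of a primary alcohol stops at the aldehyde and is mild enough for the acetonide.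

Step 6
Reactants: 9 4-[(4S)-6,6-dimethyl-5,7-dioxaspiro[2.5]octan-4-yl]-3,3-dimethylbutanal; 10 tert-butyl 2-(bromomethyl)prop-2-enoate
Product: 12 tert-butyl (4S)-7-[(4S)-6,6-dimethyl-5,7-dioxaspiro[2.5]octan-4-yl]-4-hydroxy-6,6-dimethyl-2-methylideneheptanoate, via silyl ether 11 (not isolated)
Conditions: CrCl2 (10 mol %), chiral carbazole-bis(oxazoline) ligand (12 mol %), Mn, TMSCl, THF, rt; then citric acid, MeOH, 0 °C
Reagents that add atoms: none
Why: Catalytic asymmetric Nozaki–Hiyama–Kishi allylation, in which the ligand-bound 2-(alkoxycarbonyl)allyl chromium species should add through a closed chair transition state to the Re face of 9 (the ligand enantiomer is chosen for this) and so set the (S)-carbinol that becomes C10, while TMSCl turns the chromium over and the tert-butyl ester resists lactonisation on desilylation.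

Step 7
Reactants: 12 tert-butyl (4S)-7-[(4S)-6,6-dimethyl-5,7-dioxaspiro[2.5]octan-4-yl]-4-hydroxy-6,6-dimethyl-2-methylideneheptanoate; 13 angelic acid [(2Z)-2-methylbut-2-enoic acid]
Product: 15 tert-butyl (4S)-7-[(4S)-6,6-dimethyl-5,7-dioxaspiro[2.5]octan-4-yl]-6,6-dimethyl-2-methylidene-4-{[(2Z)-2-methylbut-2-enoyl]oxy}heptanoate, via mixed anhydride 14 (not isolated)
Conditions: 13, 2,4,6-trichlorobenzoyl chloride, Et3N, toluene, rt; then 12, toluene, 80 °C (no DMAP)
Reagents that add atoms: none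
Why: Yamaguchi-type esterification via mixed anhydride 14 run without a nucleophilic catalyst, the variant that transfers the angeloyl group without Z-to-E isomerisation to the tiglate.

Step 8
Reactants: 15 tert-butyl (4S)-7-[(4S)-6,6-dimethyl-5,7-dioxaspiro[2.5]octan-4-yl]-6,6-dimethyl-2-methylidene-4-{[(2Z)-2-methylbut-2-enoyl]oxy}heptanoate
Product: 16 tert-butyl (2RS,4R)-7-[(4S)-6,6-dimethyl-5,7-dioxaspiro[2.5]octan-4-yl]-6,6-dimethyl-4-{[(2Z)-2-methylbut-2-enoyl]oxy}-2-{[(4-methylphenyl)sulfanyl]methyl}heptanoate (the C4 descriptor changes only because C2 becomes sp3; no bond at C4 is touched)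
Conditions: 4-MeC6H4SH (1.05 equiv), Et3N (5 mol %), BHT (cat.), CH2Cl2, 0 °C → rt, N2, dark
Reagents that add atoms: 4-methylbenzenethiol Cc1ccc(S)cc1
Why: Base-catalysed thia-Michael addition is much faster at the unsubstituted terminus of the 1,1-disubstituted acrylate than at the β-methylated angelate, and the new centre at C2 is formed unselectively because step 9 removes it.

Step 9
Reactants: 16 tert-butyl (2RS,4R)-7-[(4S)-6,6-dimethyl-5,7-dioxaspiro[2.5]octan-4-yl]-6,6-dimethyl-4-{[(2Z)-2-methylbut-2-enoyl]oxy}-2-{[(4-methylphenyl)sulfanyl]methyl}heptanoate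
Product: 18 tert-butyl (4S)-7-[(4S)-6,6-dimethyl-5,7-dioxaspiro[2.5]octan-4-yl]-6,6-dimethyl-4-{[(2Z)-2-methylbut-2-enoyl]oxy}-2-{(E)-[(4-methylphenyl)sulfanyl]methylidene}heptanoate, via α-chloro sulfide 17 (not isolated)
Conditions: NCS (1.05 equiv), CH2Cl2, 0 °C → rt; then Et3N, 0 °C
Reagents that add atoms: none
Why: Chlorination of the sulfide by NCS through the chlorosulfonium ion (Pummerer-type α-chlorination at the only aliphatic α-carbon) and base-induced loss of HCl, for which only the ester α-hydrogen is available, should give the conjugated β-arylthio acrylate regiospecifically.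

Step 10
Reactants: 18 tert-butyl (4S)-7-[(4S)-6,6-dimethyl-5,7-dioxaspiro[2.5]octan-4-yl]-6,6-dimethyl-4-{[(2Z)-2-methylbut-2-enoyl]oxy}-2-{(E)-[(4-methylphenyl)sulfanyl]methylidene}heptanoate
Product: 19 tert-butyl (4S)-7-[(4S)-6,6-dimethyl-5,7-dioxaspiro[2.5]octan-4-yl]-6,6-dimethyl-4-{[(2Z)-2-methylbut-2-enoyl]oxy}-2-[(E)-(4-methylbenzenesulfonyl)methylidene]heptanoate
Conditions: mCPBA (2.3 equiv), NaHCO3, CH2Cl2, 0 °C → rt
Reagents that add atoms: 3-chloroperoxybenzoic acid OOC(=O)c1cccc(Cl)c1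
Why: Peracid oxidation of sulfide to sulfone under buffered, base-free conditions gives the β-sulfonyl acrylate without base-mediated drift of the double bond to the allyl sulfone, the electron-poor alkenes being inert to mCPBA.

Step 11
Reactants: 19 tert-butyl (4S)-7-[(4S)-6,6-dimethyl-5,7-dioxaspiro[2.5]octan-4-yl]-6,6-dimethyl-4-{[(2Z)-2-methylbut-2-enoyl]oxy}-2-[(E)-(4-methylbenzenesulfonyl)methylidene]heptanoate
Product: 20 tert-butyl (4S,8S)-8-hydroxy-8-[1-(hydroxymethyl)cyclopropyl]-6,6-dimethyl-4-{[(2Z)-2-methylbut-2-enoyl]oxy}-2-[(E)-(4-methylbenzenesulfonyl)methylidene]octanoate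
Conditions: AcOH/H2O/THF (3:1:1), 45 °C
Reagents that add atoms: none
Why: Acid-catalysed acetal hydrolysis under conditions too mild for the tert-butyl ester, the angelate or the vinyl sulfone.

Step 12
Reactants: 20 tert-butyl (4S,8S)-8-hydroxy-8-[1-(hydroxymethyl)cyclopropyl]-6,6-dimethyl-4-{[(2Z)-2-methylbut-2-enoyl]oxy}-2-[(E)-(4-methylbenzenesulfonyl)methylidene]octanoate
Product: 21 tert-butyl (4S,8S)-8-hydroxy-8-[1-(iodomethyl)cyclopropyl]-6,6-dimethyl-4-{[(2Z)-2-methylbut-2-enoyl]oxy}-2-[(E)-(4-methylbenzenesulfonyl)methylidene]octanoate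
Conditions: PPh3, I2 (pre-mixed), 2,6-lutidine, CH2Cl2, 0 °C, dark
Reagents that add atoms: iodine II
Why: Appel-type iodination in which the primary oxyphosphonium ion is displaced by iodide in an SN2 reaction that cyclopropylcarbinyl centres undergo readily, the hindered secondary alcohol is left alone, and pre-formed Ph3PI2 plus a hindered base keep nucleophiles away from the vinyl sulfone.

Step 13
Reactants: 21 tert-butyl (4S,8S)-8-hydroxy-8-[1-(iodomethyl)cyclopropyl]-6,6-dimethyl-4-{[(2Z)-2-methylbut-2-enoyl]oxy}-2-[(E)-(4-methylbenzenesulfonyl)methylidene]octanoate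
Product: 23 tert-butyl (1E,6S,10S)-6-hydroxy-8,8-dimethyl-5-methylidene-10-{[(2Z)-2-methylbut-2-enoyl]oxy}cycloundec-1-ene-1-carboxylate, via but-3-enyl radical 22 (not isolated)
Conditions: (Bu3Sn)2 (1.5 equiv), hν (sunlamp, Pyrex), benzene, 40 °C, slow addition of 21 (final 1 mM)
Reagents that add atoms: none
Why: Bu3Sn• from photolysis of the ditin abstracts iodine from 21, and the (1-substituted cyclopropyl)methyl radical opens by strain-driven β-scission (a radical-clock process of about 10^8 s−1) to the 3-substituted but-3-enyl radical 22, which creates the exocyclic C5=CH2 and places the radical on C3 (target numbering). Radical 22 adds in 11-endo-trig mode to C2, the sulfonyl-bearing β-carbon of the acrylate (polarity-matched Giese-type addition), forming the C2–C3 bond and the eleven-membered ring, and the α-ester radical at C1 then expels the arenesulfonyl radical, which regenerates Bu3Sn• from the ditin. The closest known reaction types are desulfonylative radical alkenylation with vinyl sulfones, radical macrocyclisation onto acrylates and cyclopropylcarbinyl radical ring opening. No stereocentre is formed; the (E)-geometry (C3 cis to C11, ester trans to C3) should arise from the less strained rotamer in the β-scission, this tiglate-like arrangement also being the thermodynamic one, and it does not depend on the geometry of 21. The step needs intramolecular addition to beat oligomerisation, which high dilution, the absence of any hydrogen donor and the doubly activated, sterically open C2 should secure, while attack on the angelate is disfavoured because its β-carbon is methyl-substituted. The iodide is used so that halogen abstraction outruns addition of the stannyl radical to the vinyl sulfone.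

Step 14
Reactants: 23 tert-butyl (1E,6S,10S)-6-hydroxy-8,8-dimethyl-5-methylidene-10-{[(2Z)-2-methylbut-2-enoyl]oxy}cycloundec-1-ene-1-carboxylate
Product: 25 (1E,6S,10S)-6-hydroxy-8,8-dimethyl-5-methylidene-10-{[(2Z)-2-methylbut-2-enoyl]oxy}cycloundec-1-ene-1-carboxylic acid, via bis-silyl derivative 24 (not isolated)
Conditions: TMSOTf, 2,6-lutidine, CH2Cl2, 0 °C → rt; then aq. citric acid, THF/MeOH
Reagents that add atoms: none
Why: TMSOTf with 2,6-lutidine silylates the ester carbonyl and expels isobutene to give silyl ester 24 (the alcohol being silylated in passing), and both silyl groups hydrolyse on mild aqueous work-up, so the allylic alcohol, the exocyclic alkene and the angelate are not exposed to strong protic acid.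

Compound list
1 | tert-butyl cyclopropanecarboxylate | CC(C)(C)OC(=O)C1CC1 | starting material
2 | 3,3-dimethylglutaric anhydride (4,4-dimethyloxane-2,6-dione) | CC1(C)CC(=O)OC(=O)C1 | starting material
3 | lithium enolate of 1 (lithium tert-butoxy(cyclopropylidene)methanolate) | [Li+].[O-]C(OC(C)(C)C)=C1CC1 | intermediate
4 | 5-[1-(tert-butoxycarbonyl)cyclopropyl]-3,3-dimethyl-5-oxopentanoic acid | CC(C)(C)OC(=O)C1(CC1)C(=O)CC(C)(C)CC(=O)O | intermediate
5 | (5S)-5-[1-(tert-butoxycarbonyl)cyclopropyl]-5-hydroxy-3,3-dimethylpentanoic acid | CC(C)(C)OC(=O)C1(CC1)[C@@H](O)CC(C)(C)CC(=O)O | intermediate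
6 | tert-butyl 1-[(2S)-4,4-dimethyl-6-oxooxan-2-yl]cyclopropane-1-carboxylate | CC(C)(C)OC(=O)C1(CC1)[C@@H]1CC(C)(C)CC(=O)O1 | intermediate
7 | (1S)-1-[1-(hydroxymethyl)cyclopropyl]-3,3-dimethylpentane-1,5-diol | OCC1(CC1)[C@@H](O)CC(C)(C)CCO | intermediate
8 | 4-[(4S)-6,6-dimethyl-5,7-dioxaspiro[2.5]octan-4-yl]-3,3-dimethylbutan-1-ol | OCCC(C)(C)C[C@@H]1OC(C)(C)OCC12CC2 | intermediate
9 | 4-[(4S)-6,6-dimethyl-5,7-dioxaspiro[2.5]octan-4-yl]-3,3-dimethylbutanal | O=CCC(C)(C)C[C@@H]1OC(C)(C)OCC12CC2 | intermediate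
10 | tert-butyl 2-(bromomethyl)prop-2-enoate | C=C(CBr)C(=O)OC(C)(C)C | starting material
11 | tert-butyl (4S)-7-[(4S)-6,6-dimethyl-5,7-dioxaspiro[2.5]octan-4-yl]-6,6-dimethyl-2-methylidene-4-[(trimethylsilyl)oxy]heptanoate | C=C(C[C@@H](O[Si](C)(C)C)CC(C)(C)C[C@@H]1OC(C)(C)OCC12CC2)C(=O)OC(C)(C)C | intermediate
12 | tert-butyl (4S)-7-[(4S)-6,6-dimethyl-5,7-dioxaspiro[2.5]octan-4-yl]-4-hydroxy-6,6-dimethyl-2-methylideneheptanoate | C=C(C[C@@H](O)CC(C)(C)C[C@@H]1OC(C)(C)OCC12CC2)C(=O)OC(C)(C)C | intermediate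
13 | angelic acid, (2Z)-2-methylbut-2-enoic acid | C/C=C(/C)C(=O)O | starting material
14 | (2Z)-2-methylbut-2-enoic 2,4,6-trichlorobenzoic anhydride | C/C=C(/C)C(=O)OC(=O)c1c(Cl)cc(Cl)cc1Cl | intermediate
15 | tert-butyl (4S)-7-[(4S)-6,6-dimethyl-5,7-dioxaspiro[2.5]octan-4-yl]-6,6-dimethyl-2-methylidene-4-{[(2Z)-2-methylbut-2-enoyl]oxy}heptanoate | C=C(C[C@@H](OC(=O)/C(C)=C\C)CC(C)(C)C[C@@H]1OC(C)(C)OCC12CC2)C(=O)OC(C)(C)C | intermediate
16 | tert-butyl (2RS,4R)-7-[(4S)-6,6-dimethyl-5,7-dioxaspiro[2.5]octan-4-yl]-6,6-dimethyl-4-{[(2Z)-2-methylbut-2-enoyl]oxy}-2-{[(4-methylphenyl)sulfanyl]methyl}heptanoate (C2 epimers) | Cc1ccc(cc1)SCC(C[C@@H](OC(=O)/C(C)=C\C)CC(C)(C)C[C@@H]1OC(C)(C)OCC12CC2)C(=O)OC(C)(C)C | intermediate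
17 | tert-butyl (4R)-2-{chloro[(4-methylphenyl)sulfanyl]methyl}-7-[(4S)-6,6-dimethyl-5,7-dioxaspiro[2.5]octan-4-yl]-6,6-dimethyl-4-{[(2Z)-2-methylbut-2-enoyl]oxy}heptanoate (stereoisomers at C2 and the chloromethine) | Cc1ccc(cc1)SC(Cl)C(C[C@@H](OC(=O)/C(C)=C\C)CC(C)(C)C[C@@H]1OC(C)(C)OCC12CC2)C(=O)OC(C)(C)C | intermediate
18 | tert-butyl (4S)-7-[(4S)-6,6-dimethyl-5,7-dioxaspiro[2.5]octan-4-yl]-6,6-dimethyl-4-{[(2Z)-2-methylbut-2-enoyl]oxy}-2-{(E)-[(4-methylphenyl)sulfanyl]methylidene}heptanoate | Cc1ccc(cc1)S/C=C(\C[C@@H](OC(=O)/C(C)=C\C)CC(C)(C)C[C@@H]1OC(C)(C)OCC12CC2)C(=O)OC(C)(C)C | intermediate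
19 | tert-butyl (4S)-7-[(4S)-6,6-dimethyl-5,7-dioxaspiro[2.5]octan-4-yl]-6,6-dimethyl-4-{[(2Z)-2-methylbut-2-enoyl]oxy}-2-[(E)-(4-methylbenzenesulfonyl)methylidene]heptanoate | Cc1ccc(cc1)S(=O)(=O)/C=C(\C[C@@H](OC(=O)/C(C)=C\C)CC(C)(C)C[C@@H]1OC(C)(C)OCC12CC2)C(=O)OC(C)(C)C | intermediate
20 | tert-butyl (4S,8S)-8-hydroxy-8-[1-(hydroxymethyl)cyclopropyl]-6,6-dimethyl-4-{[(2Z)-2-methylbut-2-enoyl]oxy}-2-[(E)-(4-methylbenzenesulfonyl)methylidene]octanoate | Cc1ccc(cc1)S(=O)(=O)/C=C(\C[C@@H](OC(=O)/C(C)=C\C)CC(C)(C)C[C@H](O)C1(CO)CC1)C(=O)OC(C)(C)C | intermediate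
21 | tert-butyl (4S,8S)-8-hydroxy-8-[1-(iodomethyl)cyclopropyl]-6,6-dimethyl-4-{[(2Z)-2-methylbut-2-enoyl]oxy}-2-[(E)-(4-methylbenzenesulfonyl)methylidene]octanoate | Cc1ccc(cc1)S(=O)(=O)/C=C(\C[C@@H](OC(=O)/C(C)=C\C)CC(C)(C)C[C@H](O)C1(CI)CC1)C(=O)OC(C)(C)C | intermediate
22 | (4S,8S)-1-tert-butoxy-8-hydroxy-6,6-dimethyl-9-methylidene-4-{[(2Z)-2-methylbut-2-enoyl]oxy}-2-[(E)-(4-methylbenzenesulfonyl)methylidene]-1-oxoundecan-11-yl radical | Cc1ccc(cc1)S(=O)(=O)/C=C(\C[C@@H](OC(=O)/C(C)=C\C)CC(C)(C)C[C@H](O)C(=C)C[CH2])C(=O)OC(C)(C)C | intermediate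
23 | tert-butyl (1E,6S,10S)-6-hydroxy-8,8-dimethyl-5-methylidene-10-{[(2Z)-2-methylbut-2-enoyl]oxy}cycloundec-1-ene-1-carboxylate | C=C1CC/C=C(/C(=O)OC(C)(C)C)C[C@@H](OC(=O)/C(C)=C\C)CC(C)(C)C[C@@H]1O | intermediate
24 | trimethylsilyl (1E,6S,10S)-8,8-dimethyl-5-methylidene-10-{[(2Z)-2-methylbut-2-enoyl]oxy}-6-[(trimethylsilyl)oxy]cycloundec-1-ene-1-carboxylate | C=C1CC/C=C(/C(=O)O[Si](C)(C)C)C[C@@H](OC(=O)/C(C)=C\C)CC(C)(C)C[C@@H]1O[Si](C)(C)C | intermediate
25 | (1E,6S,10S)-6-hydroxy-8,8-dimethyl-5-methylidene-10-{[(2Z)-2-methylbut-2-enoyl]oxy}cycloundec-1-ene-1-carboxylic acid (CNP0263820.1) | C=C1CC/C=C(/C(=O)O)C[C@@H](OC(=O)/C(C)=C\C)CC(C)(C)C[C@@H]1O | target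

Total step count: 14. Longest linear sequence: 14 steps (from 1 and 2 to 25; 10 and 13 enter as commercial building blocks).

Steps most likely to fail

Step 13 (key step). Intermolecular radical addition may outpace the slow eleven-membered closure and give oligomers. The β-scission may erode the C1=C2 geometry. Sulfonyl radicals may add reversibly to the angelate and isomerise it towards the tiglate. The fallback sets out from 21 and comes back at 23, replacing the radical chain by a stereoretentive nickel-catalysed coupling. Morpholine (THF, 0 °C) should exchange the sulfonyl group of 21 by conjugate addition–elimination to give tert-butyl (4S,8S)-8-hydroxy-8-[1-(iodomethyl)cyclopropyl]-6,6-dimethyl-4-{[(2Z)-2-methylbut-2-enoyl]oxy}-2-[(E)-(morpholin-4-yl)methylidene]octanoate F1. Brief hydrolysis with dilute aqueous acid should give the α-formyl ester, present as its hydrogen-bonded enol, tert-butyl (4S,8S)-8-hydroxy-2-[(Z)-hydroxymethylidene]-8-[1-(iodomethyl)cyclopropyl]-6,6-dimethyl-4-{[(2Z)-2-methylbut-2-enoyl]oxy}octanoate F2. Sulfonylation under non-chelating conditions (TsCl, N-methylimidazole, Et3N, CH2Cl2, −20 °C) should give the (E)-enol tosylate, tert-butyl (4S,8S)-8-hydroxy-8-[1-(iodomethyl)cyclopropyl]-6,6-dimethyl-4-{[(2Z)-2-methylbut-2-enoyl]oxy}-2-[(E)-(tosyloxy)methylidene]octanoate F3. A reductive cross-electrophile coupling (NiBr2·dme, 4,4′-di-tert-butyl-2,2′-bipyridine, Mn, DMA, high dilution) would then join the alkyl iodide and the alkenyl tosylate of F3. The cyclopropylmethyl radical formed at nickel still opens before it is captured by the alkenylnickel species, so the same C2–C3 bond and the methylidene result, while the alkene geometry is carried over from F3 with retention and no sulfonyl radical is generated.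

Step 12. The neopentyl-type cyclopropylcarbinyl oxyphosphonium ion may ionise, with ring expansion or ring opening. The phosphine may attack the vinyl sulfone in a conjugate sense, or the secondary alcohol may be activated. The fallback sets out from 20 and comes back at 21. SOCl2 and 2,6-lutidine (CH2Cl2, −20 °C) should tie both hydroxyls into the cyclic sulfite of diol 20 (a 5,7-dioxa-6-thiaspiro[2.5]octane 6-oxide, sulfur epimers) F4. NaI in DMF (50 °C) should open it at the primary carbon only, and mild acid hydrolysis of the sulfite monoester would return 21.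

Step 6. Facial selectivity may be insufficient, and the C10 epimer would be a remote diastereomer that is hard to separate; the hydroxy ester may also lactonise. The fallback sets out from 9 (with 10) and comes back at 12. Copper-catalysed borylation of 10 (B2pin2, CuCl, KOtBu, THF) should give tert-butyl 2-[(4,4,5,5-tetramethyl-1,3,2-dioxaborolan-2-yl)methyl]prop-2-enoate F5. Allylboration of 9 with F5, catalysed by a chiral BINOL-derived phosphoric acid (the enantiomer giving Re-face addition), runs through a closed chair transition state without any metal allyl, and hydrolysis of the borate would return 12.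

Further compounds
F1 | step 13 | tert-butyl (4S,8S)-8-hydroxy-8-[1-(iodomethyl)cyclopropyl]-6,6-dimethyl-4-{[(2Z)-2-methylbut-2-enoyl]oxy}-2-[(E)-(morpholin-4-yl)methylidene]octanoate | C1COCCN1/C=C(\C[C@@H](OC(=O)/C(C)=C\C)CC(C)(C)C[C@H](O)C1(CI)CC1)C(=O)OC(C)(C)C
F2 | step 13 | tert-butyl (4S,8S)-8-hydroxy-2-[(Z)-hydroxymethylidene]-8-[1-(iodomethyl)cyclopropyl]-6,6-dimethyl-4-{[(2Z)-2-methylbut-2-enoyl]oxy}octanoate (enol form of the α-formyl ester) | O/C=C(/C[C@@H](OC(=O)/C(C)=C\C)CC(C)(C)C[C@H](O)C1(CI)CC1)C(=O)OC(C)(C)C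
F3 | step 13 | tert-butyl (4S,8S)-8-hydroxy-8-[1-(iodomethyl)cyclopropyl]-6,6-dimethyl-4-{[(2Z)-2-methylbut-2-enoyl]oxy}-2-[(E)-(tosyloxy)methylidene]octanoate | Cc1ccc(cc1)S(=O)(=O)O/C=C(\C[C@@H](OC(=O)/C(C)=C\C)CC(C)(C)C[C@H](O)C1(CI)CC1)C(=O)OC(C)(C)C
F4 | step 12 | cyclic sulfite of diol 20: tert-butyl (4S)-6,6-dimethyl-4-{[(2Z)-2-methylbut-2-enoyl]oxy}-2-[(E)-(4-methylbenzenesulfonyl)methylidene]-7-[(4S)-6-oxo-5,7-dioxa-6-thiaspiro[2.5]octan-4-yl]heptanoate | Cc1ccc(cc1)S(=O)(=O)/C=C(\C[C@@H](OC(=O)/C(C)=C\C)CC(C)(C)C[C@@H]1OS(=O)OCC12CC2)C(=O)OC(C)(C)C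
F5 | step 6 | tert-butyl 2-[(4,4,5,5-tetramethyl-1,3,2-dioxaborolan-2-yl)methyl]prop-2-enoate | C=C(CB1OC(C)(C)C(C)(C)O1)C(=O)OC(C)(C)C
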